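**Plan**

1. Retrosynthesis: remove the two O‑benzyl groups; cut the aryl–C(=O) bond (Weinreb amide plus aryl Grignard); return the C3 carbinol to a ketone; cut C2–C3 of the oxolane and, in the same operation, C3–C4, so that C3 leaves as carbon monoxide and the ring opens to a β‑(styryloxy)alkyl phenyl selenide; cut the vinylic C–O bond and the C–Se bond back to a four‑carbon chlorohydrin.
2. Forward: the chain C4–C5–CH2–C(=O) comes from ethyl (S)‑4‑chloro‑3‑hydroxybutanoate (Weinreb amide, then PhSe for Cl), and the O‑styryl arm is attached by C–O coupling. The only ring, the oxolane, arises in one radical operation that joins selenide, CO and enol ether. Ketone reduction, aryl ketone formation and debenzylation follow.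
3. Enabling feature: oxolane C2 carries the ring oxygen O1 and a benzylic CH2, so C2 and that CH2 are the two carbons of an aryl enol ether, and a radical adding at C2 leaves a benzylic radical. C3 is an oxygenated carbon between C2 and the C4 methylene, i.e. the carbonyl carbon of an acyl radical made from a C4 radical and CO.
4. Stereochemistry: C5 comes from the chiral pool (the carbinol carbon of the (S)‑chlorohydrin ester, no bond to it is ever broken). C2 is set by 1,3‑induction from C5 in the 5‑exo cyclisation (2,5‑cis), with both enol ether geometries converging. C3 is set by hydride attack anti to the two cis substituents (all‑cis).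

Key step: step 5

Remark: the oxolane is numbered O1, C2 (arylmethyl‑bearing), C3 (carbinol), C4, C5 (bearing the CH2C(=O)Ar arm); compounds 1, 4 and 13 are taken as purchasable and both phenols are carried as benzyl ethers.

**Route**

Step 1
Reactants: 1 ethyl (S)‑4‑chloro‑3‑hydroxybutanoate
Product: 2 (S)‑4‑chloro‑3‑hydroxy‑N‑methoxy‑N‑methylbutanamide
Conditions: MeNH(OMe)·HCl, AlMe3, CH2Cl2, 0 °C to rt; cold dilute HCl work‑up
Reagents that add atoms: N,O‑dimethylhydroxylamine hydrochloride, CNOC.Cl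
Why: Weinreb aminolysis of the ester by the aluminium amide formed from AlMe3 and the amine hydrochloride; the conditions are not basic, so the chlorohydrin should not close to an epoxide, and the stereocenter is untouched.

Step 2
Reactants: 2 (S)‑4‑chloro‑3‑hydroxy‑N‑methoxy‑N‑methylbutanamide
Product: 3 (S)‑3‑hydroxy‑N‑methoxy‑N‑methyl‑4‑(phenylselanyl)butanamide
Conditions: (PhSe)2, NaBH4, EtOH, 0 °C until gas evolution stops; then 2, rt
Reagents that add atoms: diphenyl diselenide, c1ccc(cc1)[Se][Se]c1ccccc1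
Why: SN2 displacement of the primary chloride by the soft, weakly basic benzeneselenolate; no bond to the carbinol carbon is broken, so its configuration is kept, and the borohydride is consumed in making the selenolate before the amide is added.

Step 3
Reactants: 4 (E)‑3‑[4‑(benzyloxy)‑3‑methoxyphenyl]prop‑2‑enoic acid
Product: 5 (E)‑1‑(benzyloxy)‑4‑(2‑iodoethenyl)‑2‑methoxybenzene
Conditions: NIS, Et3N (cat.), CH2Cl2, rt
Reagents that add atoms: N‑iodosuccinimide, O=C1CCC(=O)N1I
Why: Catalytic Hunsdiecker‑type iododecarboxylation, which works best for electron‑rich cinnamic acids and should give the (E)‑vinyl iodide through iodination at the α‑carbon and loss of CO2 from the benzylic cation.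

Step 4
Reactants: 3 (S)‑3‑hydroxy‑N‑methoxy‑N‑methyl‑4‑(phenylselanyl)butanamide; 5 (E)‑1‑(benzyloxy)‑4‑(2‑iodoethenyl)‑2‑methoxybenzene
Product: 6 (S)‑3‑{[(E)‑2‑(4‑benzyloxy‑3‑methoxyphenyl)ethenyl]oxy}‑N‑methoxy‑N‑methyl‑4‑(phenylselanyl)butanamide
Conditions: CuI (cat.), 3,4,7,8‑tetramethyl‑1,10‑phenanthroline (cat.), Cs2CO3, toluene, 80 °C
Reagents that add atoms: none
Why: Ullmann‑type copper‑catalysed C–O coupling of an aliphatic alcohol with a vinyl iodide, with retention of the alkene geometry; the carbonate base is too weak to enolise the amide, and the O–C(sp3) bond of the carbinol is not involved, so its configuration is kept.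

Step 5
Reactants: 6 (S)‑3‑{[(E)‑2‑(4‑benzyloxy‑3‑methoxyphenyl)ethenyl]oxy}‑N‑methoxy‑N‑methyl‑4‑(phenylselanyl)butanamide; 7 carbon monoxide
Product: 11 2‑[(2R,5R)‑5‑(4‑benzyloxy‑3‑methoxybenzyl)‑4‑oxooxolan‑2‑yl]‑N‑methoxy‑N‑methylacetamide (2,5‑cis oxolan‑3‑one), via primary alkyl radical 8 (not isolated), via acyl radical 9 (not isolated), via cyclised benzylic radical 10 (not isolated)
Conditions: CO (80 atm), (TMS)3SiH, AIBN, benzene (0.02 M), 80 °C, autoclave
Reagents that add atoms: none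
Why: The tris(trimethylsilyl)silyl radical abstracts the PhSe group to give primary radical 8, which is intercepted by CO under pressure to give acyl radical 9; this closes onto the oxygen‑bearing alkene carbon of the styryl ether, and the benzylic radical 10 so formed takes a hydrogen atom from the silane, which carries the chain. The closest known reaction type is the radical carbonylation/reductive cyclisation of O‑vinylated β‑hydroxyalkyl phenyl selenides (and the cyclisation of acyl selenides onto β‑alkoxyacrylates) to oxolan‑3‑ones, the aryl group here taking the radical‑stabilising role of the ester. The oxolane ring closes in a 5‑exo‑trig mode by C2–C3 bond formation, C3 itself having entered as CO one elementary step earlier. The one new stereocenter, C2, is controlled by the existing C5 center: in the chair‑like transition state the C5 side chain and the alkene both sit pseudo‑equatorial, which should give the 2,5‑cis ketone, and because the aryl‑bearing alkene carbon ends as a CH2 group, both enol ether geometries converge on the same product. The step needs CO capture to outrun hydrogen transfer to 8 (secured by the CO pressure and dilute silane, and by 8 having only a strained 4‑exo or a 5‑endo path to the alkene), and it needs exo attack at C2, which the aryl group secures by making the adduct radical benzylic.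

Step 6
Reactants: 11 2‑[(2R,5R)‑5‑(4‑benzyloxy‑3‑methoxybenzyl)‑4‑oxooxolan‑2‑yl]‑N‑methoxy‑N‑methylacetamide
Product: 12 2‑[(2R,4R,5R)‑5‑(4‑benzyloxy‑3‑methoxybenzyl)‑4‑hydroxyoxolan‑2‑yl]‑N‑methoxy‑N‑methylacetamide
Conditions: LiBH(s‑Bu)3, THF, −78 °C; aq NH4Cl
Reagents that add atoms: none
Why: Substrate‑controlled ketone reduction in which the bulky hydride attacks the face opposite to the cis C2 and C5 substituents, which should give the all‑cis alcohol; the Weinreb amide is inert at −78 °C, and the cold, non‑basic quench protects the epimerisable C2 center.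

Step 7
Reactants: 12 2‑[(2R,4R,5R)‑5‑(4‑benzyloxy‑3‑methoxybenzyl)‑4‑hydroxyoxolan‑2‑yl]‑N‑methoxy‑N‑methylacetamide; 13 1‑(benzyloxy)‑4‑bromo‑2‑methoxybenzene
Product: 15 2‑[(2R,4R,5R)‑5‑(4‑benzyloxy‑3‑methoxybenzyl)‑4‑hydroxyoxolan‑2‑yl]‑1‑[4‑(benzyloxy)‑3‑methoxyphenyl]ethan‑1‑one, via aryl Grignard reagent 14 (not isolated)
Conditions: Mg, THF, 40 °C (13 to 14); then 12 added to excess 14, THF, 0 °C; aq NH4Cl
Reagents that add atoms: none
Why: Weinreb ketone synthesis in which the Grignard reagent first deprotonates the hydroxyl and then adds once to the amide, giving a chelated tetrahedral intermediate that releases the aryl ketone only on neutral work‑up, so over‑addition and base‑induced retro‑oxa‑Michael opening at C5 should be avoided.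

Step 8
Reactants: 15 2‑[(2R,4R,5R)‑5‑(4‑benzyloxy‑3‑methoxybenzyl)‑4‑hydroxyoxolan‑2‑yl]‑1‑[4‑(benzyloxy)‑3‑methoxyphenyl]ethan‑1‑one
Product: 16 renealtin A, 2‑[(2R,4R,5R)‑4‑hydroxy‑5‑(4‑hydroxy‑3‑methoxybenzyl)oxolan‑2‑yl]‑1‑(4‑hydroxy‑3‑methoxyphenyl)ethan‑1‑one
Conditions: H2 (1 atm), 10% Pd/C, EtOAc, rt
Reagents that add atoms: none
Why: Hydrogenolysis of the two aryl benzyl ethers under neutral conditions, which should leave the electron‑rich aryl ketone, the homobenzylic ring C–O bond and the base‑sensitive β‑alkoxy ketone (C5) untouched.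

**Compound list**

1 | ethyl (S)‑4‑chloro‑3‑hydroxybutanoate | CCOC(=O)C[C@H](O)CCl | starting material
2 | (S)‑4‑chloro‑3‑hydroxy‑N‑methoxy‑N‑methylbutanamide | CON(C)C(=O)C[C@H](O)CCl | intermediate
3 | (S)‑3‑hydroxy‑N‑methoxy‑N‑methyl‑4‑(phenylselanyl)butanamide | CON(C)C(=O)C[C@H](O)C[Se]c1ccccc1 | intermediate
4 | (E)‑3‑[4‑(benzyloxy)‑3‑methoxyphenyl]prop‑2‑enoic acid | COc1cc(/C=C/C(=O)O)ccc1OCc1ccccc1 | starting material
5 | (E)‑1‑(benzyloxy)‑4‑(2‑iodoethenyl)‑2‑methoxybenzene | COc1cc(/C=C/I)ccc1OCc1ccccc1 | intermediate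
6 | (S)‑3‑{[(E)‑2‑(4‑benzyloxy‑3‑methoxyphenyl)ethenyl]oxy}‑N‑methoxy‑N‑methyl‑4‑(phenylselanyl)butanamide | CON(C)C(=O)C[C@H](O/C=C/c1ccc(OCc2ccccc2)c(OC)c1)C[Se]c1ccccc1 | intermediate
7 | carbon monoxide | [C-]#[O+] | starting material
8 | primary alkyl radical formed from 6 by loss of PhSe | CON(C)C(=O)C[C@H](O/C=C/c1ccc(OCc2ccccc2)c(OC)c1)[CH2] | intermediate
9 | acyl radical formed from 8 and CO | CON(C)C(=O)C[C@H](O/C=C/c1ccc(OCc2ccccc2)c(OC)c1)C[C]=O | intermediate
10 | cyclised benzylic radical (2,5‑cis oxolan‑3‑one) | COc1cc([CH][C@H]2O[C@@H](CC(=O)N(C)OC)CC2=O)ccc1OCc1ccccc1 | intermediate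
11 | 2‑[(2R,5R)‑5‑(4‑benzyloxy‑3‑methoxybenzyl)‑4‑oxooxolan‑2‑yl]‑N‑methoxy‑N‑methylacetamide | COc1cc(C[C@H]2O[C@@H](CC(=O)N(C)OC)CC2=O)ccc1OCc1ccccc1 | intermediate
12 | 2‑[(2R,4R,5R)‑5‑(4‑benzyloxy‑3‑methoxybenzyl)‑4‑hydroxyoxolan‑2‑yl]‑N‑methoxy‑N‑methylacetamide | COc1cc(C[C@H]2O[C@@H](CC(=O)N(C)OC)C[C@H]2O)ccc1OCc1ccccc1 | intermediate
13 | 1‑(benzyloxy)‑4‑bromo‑2‑methoxybenzene | COc1cc(Br)ccc1OCc1ccccc1 | starting material
14 | [4‑(benzyloxy)‑3‑methoxyphenyl]magnesium bromide | COc1cc([Mg]Br)ccc1OCc1ccccc1 | intermediate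
15 | 2‑[(2R,4R,5R)‑5‑(4‑benzyloxy‑3‑methoxybenzyl)‑4‑hydroxyoxolan‑2‑yl]‑1‑[4‑(benzyloxy)‑3‑methoxyphenyl]ethan‑1‑one | COc1cc(C[C@H]2O[C@@H](CC(=O)c3ccc(OCc4ccccc4)c(OC)c3)C[C@H]2O)ccc1OCc1ccccc1 | intermediate
16 | renealtin A | COc1cc(C[C@H]2O[C@@H](CC(=O)c3ccc(O)c(OC)c3)C[C@H]2O)ccc1O | target

**Step count and risks**

Total step count: 8. Longest linear sequence: 7 (steps 1, 2, 4, 5, 6, 7, 8).

Step 5 (carbonylative radical cyclisation). Hydrogen transfer to the primary radical may outrun CO capture, chain transfer at the benzylic radical may be slow, or the 2,5‑cis selectivity at 80 °C may be insufficient. The fallback drops CO and closes the same bond from a preformed acyl selenide at room temperature. It sets out from vinyl iodide 5, which is coupled under the conditions of step 4 with purchased ethyl (S)‑4‑cyano‑3‑hydroxybutanoate to give ethyl (S)‑3‑{[(E)‑2‑(4‑benzyloxy‑3‑methoxyphenyl)ethenyl]oxy}‑4‑cyanobutanoate F1. Here the ester arm becomes C4/C3 of the ring and the nitrile arm becomes the aryl ketone, which is why the (S)‑cyano ester is the right enantiomer. Me2AlSePh (from AlMe3 and PhSeH, CH2Cl2, 0 °C) should convert the ester directly into Se‑phenyl (S)‑3‑{[(E)‑2‑(4‑benzyloxy‑3‑methoxyphenyl)ethenyl]oxy}‑4‑cyanobutaneselenoate F2. (TMS)3SiH with Et3B and air in benzene at rt should then give 2‑[(2S,5R)‑5‑(4‑benzyloxy‑3‑methoxybenzyl)‑4‑oxooxolan‑2‑yl]acetonitrile F3 by 5‑exo acyl radical cyclisation. Reduction with LiBH(s‑Bu)3 at −78 °C should give 2‑[(2S,4R,5R)‑5‑(4‑benzyloxy‑3‑methoxybenzyl)‑4‑hydroxyoxolan‑2‑yl]acetonitrile F4. Addition of excess Grignard reagent 14 to the nitrile and hydrolysis of the ketimine with aqueous HCl brings the route back at compound 15.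

Step 4 (copper‑catalysed O‑vinylation). The hindered secondary alcohol may couple sluggishly, the selenide may inhibit the catalyst, or the β‑hydroxy amide may dehydrate under base at 80 °C. The fallback builds the vinylic C–O bond by acid‑mediated acetalisation and elimination and sets out from alcohol 3. Purchased 4‑(benzyloxy)‑3‑methoxybenzaldehyde is converted by Wittig methoxymethylenation (MeOCH2PPh3Cl, KOt‑Bu, THF) into 1‑(benzyloxy)‑2‑methoxy‑4‑(2‑methoxyethenyl)benzene F5. Alcohol 3 adds to F5 under PPTS catalysis in CH2Cl2 to give the mixed acetal (3S)‑3‑{2‑[4‑(benzyloxy)‑3‑methoxyphenyl]‑1‑methoxyethoxy}‑N‑methoxy‑N‑methyl‑4‑(phenylselanyl)butanamide F6. TMSOTf and i‑Pr2NEt in CH2Cl2 at −20 °C should eliminate methanol to give compound 6 together with its geometric isomer (S)‑3‑{[(Z)‑2‑(4‑benzyloxy‑3‑methoxyphenyl)ethenyl]oxy}‑N‑methoxy‑N‑methyl‑4‑(phenylselanyl)butanamide F7. Both isomers converge in step 5, so the route is rejoined at compound 6.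

Step 7 (Grignard addition with a free hydroxyl). The magnesium alkoxide may attack the amide intramolecularly (lactonisation, then double addition), or α‑deprotonation may open the ring by β‑elimination. The fallback masks the hydroxyl and sets out from alcohol 12. TESCl and imidazole in CH2Cl2 should give 2‑[(2R,4R,5R)‑5‑(4‑benzyloxy‑3‑methoxybenzyl)‑4‑(triethylsilyloxy)oxolan‑2‑yl]‑N‑methoxy‑N‑methylacetamide F8. A slight excess of Grignard reagent 14 at 0 °C should give 2‑[(2R,4R,5R)‑5‑(4‑benzyloxy‑3‑methoxybenzyl)‑4‑(triethylsilyloxy)oxolan‑2‑yl]‑1‑[4‑(benzyloxy)‑3‑methoxyphenyl]ethan‑1‑one F9. AcOH/THF/H2O at rt removes the silyl group and the route is rejoined at compound 15.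

Further compounds
F1 | step 5 | ethyl (S)‑3‑{[(E)‑2‑(4‑benzyloxy‑3‑methoxyphenyl)ethenyl]oxy}‑4‑cyanobutanoate | CCOC(=O)C[C@@H](O/C=C/c1ccc(OCc2ccccc2)c(OC)c1)CC#N
F2 | step 5 | Se‑phenyl (S)‑3‑{[(E)‑2‑(4‑benzyloxy‑3‑methoxyphenyl)ethenyl]oxy}‑4‑cyanobutaneselenoate | N#CC[C@H](O/C=C/c1ccc(OCc2ccccc2)c(OC)c1)CC(=O)[Se]c1ccccc1
F3 | step 5 | 2‑[(2S,5R)‑5‑(4‑benzyloxy‑3‑methoxybenzyl)‑4‑oxooxolan‑2‑yl]acetonitrile | COc1cc(C[C@H]2O[C@@H](CC#N)CC2=O)ccc1OCc1ccccc1
F4 | step 5 | 2‑[(2S,4R,5R)‑5‑(4‑benzyloxy‑3‑methoxybenzyl)‑4‑hydroxyoxolan‑2‑yl]acetonitrile | COc1cc(C[C@H]2O[C@@H](CC#N)C[C@H]2O)ccc1OCc1ccccc1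
F5 | step 4 | 1‑(benzyloxy)‑2‑methoxy‑4‑(2‑methoxyethenyl)benzene (E/Z mixture) | COC=Cc1ccc(OCc2ccccc2)c(OC)c1
F6 | step 4 | (3S)‑3‑{2‑[4‑(benzyloxy)‑3‑methoxyphenyl]‑1‑methoxyethoxy}‑N‑methoxy‑N‑methyl‑4‑(phenylselanyl)butanamide (both acetal epimers) | CON(C)C(=O)C[C@H](OC(OC)Cc1ccc(OCc2ccccc2)c(OC)c1)C[Se]c1ccccc1
F7 | step 4 | (S)‑3‑{[(Z)‑2‑(4‑benzyloxy‑3‑methoxyphenyl)ethenyl]oxy}‑N‑methoxy‑N‑methyl‑4‑(phenylselanyl)butanamide | CON(C)C(=O)C[C@H](O/C=C\c1ccc(OCc2ccccc2)c(OC)c1)C[Se]c1ccccc1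
F8 | step 7 | 2‑[(2R,4R,5R)‑5‑(4‑benzyloxy‑3‑methoxybenzyl)‑4‑(triethylsilyloxy)oxolan‑2‑yl]‑N‑methoxy‑N‑methylacetamide | COc1cc(C[C@H]2O[C@@H](CC(=O)N(C)OC)C[C@H]2O[Si](CC)(CC)CC)ccc1OCc1ccccc1
F9 | step 7 | 2‑[(2R,4R,5R)‑5‑(4‑benzyloxy‑3‑methoxybenzyl)‑4‑(triethylsilyloxy)oxolan‑2‑yl]‑1‑[4‑(benzyloxy)‑3‑methoxyphenyl]ethan‑1‑one | COc1cc(C[C@H]2O[C@@H](CC(=O)c3ccc(OCc4ccccc4)c(OC)c3)C[C@H]2O[Si](CC)(CC)CC)ccc1OCc1ccccc1
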